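The route rests on cutting ring A between C3 and its formyl carbon and between C4 and its phenolic oxygen: both bonds are made at once when the C3–C4 aryne of ring A takes up the C=O unit of N,N-dimethylformamide. The step exploits the C3 formyl group flanked by oxygens at C2 and C4 of ring A; the C2 allyloxy group steers oxygen to C4 and carbon to C3. The precursor is the fully assembled benzyl depside carrying a C3 trimethylsilyl group, a C4 triflate and a C2 allyl ether on ring A, with ring B masked as allyl ester bis(allyl ether); one palladium-catalysed deallylation then gives alectorialic acid.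

Key step: step 12

Remark: both rings are numbered as benzoates (ring A: C1 ester carbon, C2 O, C3 CHO, C4 O, C6 CH3; ring B: C1 CO2H, C2 O, C3 CH3, C4 O, C6 CH2O); "ring-B benzyl" stands for [3,5-bis(allyloxy)-2-(allyloxycarbonyl)-4-methylphenyl]methyl; organolithium and charged intermediates are drawn as monomeric formal structures.

Step 1
Reactants: 1 orcinol (5-methylbenzene-1,3-diol, anhydrous)
Product: 2 1,3-bis(methoxymethoxy)-5-methylbenzene
Conditions: NaH, MOMCl, DMF, 0 °C to rt
Reagents that add atoms: chloromethyl methyl ether, COCCl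
Why: Williamson-type O-alkylation of both phenoxides should give the bis-acetal, whose two OCH2OMe groups serve as ortho-directing groups in the next two steps.

Step 2
Reactants: 2 1,3-bis(methoxymethoxy)-5-methylbenzene
Product: 4 [2,6-bis(methoxymethoxy)-4-methylphenyl]trimethylsilane, via C2 aryllithium 3 (not isolated)
Conditions: n-BuLi, THF, 0 °C to rt; then TMSCl, 0 °C to rt
Reagents that add atoms: chlorotrimethylsilane, C[Si](C)(C)Cl
Why: Directed ortho-metalation should occur at the carbon between the two MOM ethers, the most acidic and doubly coordinated site, and the aryllithium is silylated.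

Step 3
Reactants: 4 [2,6-bis(methoxymethoxy)-4-methylphenyl]trimethylsilane
Product: 6 2,4-bis(methoxymethoxy)-6-methyl-3-(trimethylsilyl)benzoic acid, via ring aryllithium 5 (not isolated)
Conditions: s-BuLi, TMEDA, THF, −78 °C; then CO2, −78 °C to rt; 1 M HCl to pH 4, 0 °C
Reagents that add atoms: carbon dioxide, O=C=O
Why: With the position between the oxygens blocked by silicon, a second directed ortho-metalation should take place beside a MOM ether and the methyl group (the two such sites are equivalent by symmetry), and carboxylation of the aryllithium gives the ring-A acid.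

Step 4
Reactants: 7 atraric acid (methyl 2,4-dihydroxy-3,6-dimethylbenzoate)
Product: 8 methyl 2,4-bis(allyloxy)-3,6-dimethylbenzoate
Conditions: allyl bromide, K2CO3, DMF, 60 °C
Reagents that add atoms: allyl bromide, C=CCBr
Why: Williamson etherification of both phenols, the chelated C2 phenol included under these forcing but non-hydrolytic conditions, installs the groups that the final deallylation removes.

Step 5
Reactants: 8 methyl 2,4-bis(allyloxy)-3,6-dimethylbenzoate
Product: 11 5,7-bis(allyloxy)-6-methylisobenzofuran-1(3H)-one, via benzylic lithium species 9 (not isolated), via lithium alkoxide 10 (not isolated)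
Conditions: LiN(i-Pr)2, THF, −78 °C; then 2-(phenylsulfonyl)-3-phenyloxaziridine, −78 to 0 °C; 1 M HCl
Reagents that add atoms: 2-(phenylsulfonyl)-3-phenyloxaziridine, O=S(=O)(c1ccccc1)N1OC1c1ccccc1
Why: Lateral lithiation of the ortho-toluate should touch only the C6 methyl group, whose anion is conjugated with the ester; oxygen transfer from the N-sulfonyloxaziridine (Davis hydroxylation) gives the benzylic alkoxide, which lactonises 5-exo-trig onto the methyl ester.

Step 6
Reactants: 11 5,7-bis(allyloxy)-6-methylisobenzofuran-1(3H)-one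
Product: 13 allyl 2,4-bis(allyloxy)-6-(hydroxymethyl)-3-methylbenzoate, via potassium carboxylate 12 (not isolated)
Conditions: KOH (1.05 equiv), THF/H2O, 50 °C; evaporate; allyl bromide, DMF, rt
Reagents that add atoms: potassium hydroxide, [K+].[OH-]; allyl bromide, C=CCBr
Why: Saponification opens the lactone and SN2 alkylation of the carboxylate, far more nucleophilic than the neutral primary alcohol, should give the allyl ester with the benzylic hydroxyl free.

Step 7
Reactants: 6 2,4-bis(methoxymethoxy)-6-methyl-3-(trimethylsilyl)benzoic acid; 13 allyl 2,4-bis(allyloxy)-6-(hydroxymethyl)-3-methylbenzoate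
Product: 14 ring-B benzyl 2,4-bis(methoxymethoxy)-6-methyl-3-(trimethylsilyl)benzoate
Conditions: PPh3, DIAD, THF, 0 °C to rt
Reagents that add atoms: none
Why: Mitsunobu esterification joins the fragments by SN2 attack of the hindered carboxylate on the unhindered benzylic alkoxyphosphonium ion, so no acyl activation of the 2,6-disubstituted acid is needed.

Step 8
Reactants: 14 ring-B benzyl 2,4-bis(methoxymethoxy)-6-methyl-3-(trimethylsilyl)benzoate
Product: 15 ring-B benzyl 2-hydroxy-4-(methoxymethoxy)-6-methyl-3-(trimethylsilyl)benzoate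
Conditions: MgBr2·OEt2, n-BuSH, Et2O, 0 °C to rt
Reagents that add atoms: none
Why: Chelation-controlled acetal cleavage: magnesium held between the ring-A ester carbonyl and the C2 acetal should activate only that MOM group, the thiol takes up the methoxymethyl cation, and the C4 acetal, which has no chelating neighbour, should stay.

Step 9
Reactants: 15 ring-B benzyl 2-hydroxy-4-(methoxymethoxy)-6-methyl-3-(trimethylsilyl)benzoate
Product: 16 ring-B benzyl 2-(allyloxy)-4-(methoxymethoxy)-6-methyl-3-(trimethylsilyl)benzoate
Conditions: allyl bromide, K2CO3, DMF, 40 °C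
Reagents that add atoms: allyl bromide, C=CCBr
Why: Williamson etherification of the C2 phenol is done while C4 still carries its acetal, so that the phenoxide is never formed beside a silane that has a leaving group on its other side.

Step 10
Reactants: 16 ring-B benzyl 2-(allyloxy)-4-(methoxymethoxy)-6-methyl-3-(trimethylsilyl)benzoate
Product: 18 ring-B benzyl 2-(allyloxy)-4-hydroxy-6-methyl-3-(trimethylsilyl)benzoate, via aryl silyl ether 17 (not isolated)
Conditions: TMSOTf, 2,2′-bipyridyl, MeCN, 0 °C to rt; then H2O
Reagents that add atoms: none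
Why: Silyl triflate/bipyridyl cleavage of an aryl MOM ether passes through the aryl trimethylsilyl ether, which water hydrolyses; no protic acid is present, which should protect the electron-rich C3–Si bond from protodesilylation.

Step 11
Reactants: 18 ring-B benzyl 2-(allyloxy)-4-hydroxy-6-methyl-3-(trimethylsilyl)benzoate
Product: 19 ring-B benzyl 2-(allyloxy)-6-methyl-4-(trifluoromethanesulfonyloxy)-3-(trimethylsilyl)benzoate
Conditions: Tf2O, pyridine, CH2Cl2, 0 °C
Reagents that add atoms: trifluoromethanesulfonic anhydride, O=S(=O)(OS(=O)(=O)C(F)(F)F)C(F)(F)F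
Why: O-Sulfonylation of the only free phenol completes the ortho-silylaryl triflate; O2 is already capped, so no phenoxide can shift silicon from C3 to oxygen and release the aryne early.

Step 12
Reactants: 19 ring-B benzyl 2-(allyloxy)-6-methyl-4-(trifluoromethanesulfonyloxy)-3-(trimethylsilyl)benzoate; 20 N,N-dimethylformamide
Product: 24 ring-B benzyl 2-(allyloxy)-3-formyl-4-hydroxy-6-methylbenzoate, via ring-A aryne 21 (not isolated), via benzoxete aminal 22 (not isolated), via iminium phenolate 23 (not isolated)
Conditions: CsF, dry 20 as solvent (dilute in 19), rt; then H2O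
Reagents that add atoms: water, O
Why: Fluoride attacks silicon at C3 and triflate leaves from C4 to give aryne 21; the amide oxygen adds to C4 and the C3 aryl anion closes onto the iminium carbon, a formal [2+2] insertion of an aryne into a C=O bond, which is the known route from ortho-silylaryl triflates and formamides to salicylaldehydes. The four-membered benzoxete 22 closes by 4-exo-trig attack of the aryl anion on the iminium carbon, does not persist, and opens by 4π-electrocyclic cleavage to the iminium phenolate (ortho-quinone methide aminal) 23, which water hydrolyses to the C3 aldehyde and C4 phenol. No stereocentre is set, since the aminal carbon of 22 is transient and ends as the planar formyl carbon. The step needs regioselective addition to an unsymmetrical aryne, and the inductively withdrawing C2 allyloxy group next to C3 secures it by making the distal C4 the electrophilic terminus and placing the developing carbanion at C3 beside oxygen. It also needs the aryne to meet the amide before any other nucleophile, which the use of dry 20 as solvent at high dilution of 19 should ensure, while CsF at room temperature should leave the esters and allyl ethers untouched.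

Step 13
Reactants: 24 ring-B benzyl 2-(allyloxy)-3-formyl-4-hydroxy-6-methylbenzoate
Product: 25 alectorialic acid
Conditions: Pd(PPh3)4 (cat.), 4-MeC6H4SO2H, CH2Cl2, rt
Reagents that add atoms: none
Why: Tsuji–Trost deallylation: zerovalent palladium ionises the allyl ester and the three aryl allyl ethers and the sulfinate captures each π-allyl unit as a sulfone, a base-free medium in which the benzylic depside ester, the aldehyde and the free acid should survive.

Compound list
1 | orcinol (5-methylbenzene-1,3-diol) | Cc1cc(O)cc(O)c1 | starting material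
2 | 1,3-bis(methoxymethoxy)-5-methylbenzene | COCOc1cc(C)cc(OCOC)c1 | intermediate
3 | [2,6-bis(methoxymethoxy)-4-methylphenyl]lithium | [Li]c1c(OCOC)cc(C)cc1OCOC | intermediate (not isolated)
4 | [2,6-bis(methoxymethoxy)-4-methylphenyl]trimethylsilane | COCOc1cc(C)cc(OCOC)c1[Si](C)(C)C | intermediate
5 | [2,4-bis(methoxymethoxy)-6-methyl-3-(trimethylsilyl)phenyl]lithium | COCOc1cc(C)c([Li])c(OCOC)c1[Si](C)(C)C | intermediate (not isolated)
6 | 2,4-bis(methoxymethoxy)-6-methyl-3-(trimethylsilyl)benzoic acid | COCOc1cc(C)c(C(=O)O)c(OCOC)c1[Si](C)(C)C | intermediate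
7 | atraric acid (methyl 2,4-dihydroxy-3,6-dimethylbenzoate) | COC(=O)c1c(C)cc(O)c(C)c1O | starting material
8 | methyl 2,4-bis(allyloxy)-3,6-dimethylbenzoate | COC(=O)c1c(C)cc(OCC=C)c(C)c1OCC=C | intermediate
9 | methyl 2,4-bis(allyloxy)-6-(lithiomethyl)-3-methylbenzoate | COC(=O)c1c(C[Li])cc(OCC=C)c(C)c1OCC=C | intermediate (not isolated)
10 | lithium alkoxide of methyl 2,4-bis(allyloxy)-6-(hydroxymethyl)-3-methylbenzoate | COC(=O)c1c(CO[Li])cc(OCC=C)c(C)c1OCC=C | intermediate (not isolated)
11 | 5,7-bis(allyloxy)-6-methylisobenzofuran-1(3H)-one | O=C1OCc2cc(OCC=C)c(C)c(OCC=C)c21 | intermediate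
12 | potassium 2,4-bis(allyloxy)-6-(hydroxymethyl)-3-methylbenzoate | [K+].[O-]C(=O)c1c(CO)cc(OCC=C)c(C)c1OCC=C | intermediate (not isolated)
13 | allyl 2,4-bis(allyloxy)-6-(hydroxymethyl)-3-methylbenzoate | C=CCOC(=O)c1c(CO)cc(OCC=C)c(C)c1OCC=C | intermediate
14 | [3,5-bis(allyloxy)-2-(allyloxycarbonyl)-4-methylphenyl]methyl 2,4-bis(methoxymethoxy)-6-methyl-3-(trimethylsilyl)benzoate | COCOc1cc(C)c(C(=O)OCc2cc(OCC=C)c(C)c(OCC=C)c2C(=O)OCC=C)c(OCOC)c1[Si](C)(C)C | intermediate
15 | [3,5-bis(allyloxy)-2-(allyloxycarbonyl)-4-methylphenyl]methyl 2-hydroxy-4-(methoxymethoxy)-6-methyl-3-(trimethylsilyl)benzoate | COCOc1cc(C)c(C(=O)OCc2cc(OCC=C)c(C)c(OCC=C)c2C(=O)OCC=C)c(O)c1[Si](C)(C)C | intermediate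
16 | [3,5-bis(allyloxy)-2-(allyloxycarbonyl)-4-methylphenyl]methyl 2-(allyloxy)-4-(methoxymethoxy)-6-methyl-3-(trimethylsilyl)benzoate | COCOc1cc(C)c(C(=O)OCc2cc(OCC=C)c(C)c(OCC=C)c2C(=O)OCC=C)c(OCC=C)c1[Si](C)(C)C | intermediate
17 | [3,5-bis(allyloxy)-2-(allyloxycarbonyl)-4-methylphenyl]methyl 2-(allyloxy)-6-methyl-3-(trimethylsilyl)-4-(trimethylsilyloxy)benzoate | C[Si](C)(C)Oc1cc(C)c(C(=O)OCc2cc(OCC=C)c(C)c(OCC=C)c2C(=O)OCC=C)c(OCC=C)c1[Si](C)(C)C | intermediate (not isolated)
18 | [3,5-bis(allyloxy)-2-(allyloxycarbonyl)-4-methylphenyl]methyl 2-(allyloxy)-4-hydroxy-6-methyl-3-(trimethylsilyl)benzoate | Cc1cc(O)c([Si](C)(C)C)c(OCC=C)c1C(=O)OCc1cc(OCC=C)c(C)c(OCC=C)c1C(=O)OCC=C | intermediate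
19 | [3,5-bis(allyloxy)-2-(allyloxycarbonyl)-4-methylphenyl]methyl 2-(allyloxy)-6-methyl-4-(trifluoromethanesulfonyloxy)-3-(trimethylsilyl)benzoate | Cc1cc(OS(=O)(=O)C(F)(F)F)c([Si](C)(C)C)c(OCC=C)c1C(=O)OCc1cc(OCC=C)c(C)c(OCC=C)c1C(=O)OCC=C | intermediate
20 | N,N-dimethylformamide | CN(C)C=O | starting material
21 | ring-A C3–C4 aryne: [3,5-bis(allyloxy)-2-(allyloxycarbonyl)-4-methylphenyl]methyl 2-(allyloxy)-3,4-didehydro-6-methylbenzoate | CC1=CC#CC(OCC=C)=C1C(=O)OCc1cc(OCC=C)c(C)c(OCC=C)c1C(=O)OCC=C | intermediate (not isolated)
22 | benzoxete aminal: four-membered ring C4–O–CH(NMe2)–C3 fused to ring A of the depside (racemic at the aminal carbon) | Cc1cc2OC(N(C)C)c2c(OCC=C)c1C(=O)OCc1cc(OCC=C)c(C)c(OCC=C)c1C(=O)OCC=C | intermediate (not isolated)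
23 | iminium phenolate (ortho-quinone methide aminal): ring A with CH=N+Me2 at C3 and O− at C4 | C[N+](C)=Cc1c([O-])cc(C)c(C(=O)OCc2cc(OCC=C)c(C)c(OCC=C)c2C(=O)OCC=C)c1OCC=C | intermediate (not isolated)
24 | [3,5-bis(allyloxy)-2-(allyloxycarbonyl)-4-methylphenyl]methyl 2-(allyloxy)-3-formyl-4-hydroxy-6-methylbenzoate | Cc1cc(O)c(C=O)c(OCC=C)c1C(=O)OCc1cc(OCC=C)c(C)c(OCC=C)c1C(=O)OCC=C | intermediate
25 | alectorialic acid, 6-{[(3-formyl-2,4-dihydroxy-6-methylbenzoyl)oxy]methyl}-2,4-dihydroxy-3-methylbenzoic acid | Cc1cc(O)c(C=O)c(O)c1C(=O)OCc1cc(O)c(C)c(O)c1C(=O)O | target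

Total step count: 13. Longest linear sequence: 10 steps (1 → 25 through steps 1–3 and 7–13; the branch from 7 through steps 4–6 and 7–13 is equally long).

Steps most likely to fail

Step 12. The aryne may be consumed before the amide oxygen reaches it, for example by protonation, by addition of fluoride or of the phenolate already formed, or by reaction of the iminium phenolate with a second aryne. The hydroxy aldehyde would then not form cleanly. Fallback (sets out from 2, returns at 25): the formyl carbon is placed by directed lithiation instead of through the aryne. Lithiation of 2 at C2 (aryllithium 3) and a quench with N,N-dimethylformamide should give 2,6-bis(methoxymethoxy)-4-methylbenzaldehyde F1. Trimethyl orthoformate and pyridinium tosylate in methanol should give the dimethyl acetal 2-(dimethoxymethyl)-1,3-bis(methoxymethoxy)-5-methylbenzene F2. s-BuLi/TMEDA should lithiate F2 beside the methyl group to the lithio acetal F3; CO2 and a mildly acidic work-up that also unmasks the aldehyde should then give 3-formyl-2,4-bis(methoxymethoxy)-6-methylbenzoic acid F4. Mitsunobu esterification with 13 should give ring-B benzyl 3-formyl-2,4-bis(methoxymethoxy)-6-methylbenzoate F5. TMSOTf/2,2′-bipyridyl followed by water should remove both MOM groups to give ring-B benzyl 3-formyl-2,4-dihydroxy-6-methylbenzoate F6, and deallylation as in step 13 should give 25.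

Step 8. Both MOM groups may be lost instead of one, or the Lewis acid may cause protodesilylation at C3 of the newly freed, electron-rich phenol. Fallback (sets out from 14, returns at 19): the two oxygens are told apart by their reactivity as phenols instead of by selective acetal cleavage. TMSOTf/2,2′-bipyridyl followed by water should remove both MOM groups from 14 to give ring-B benzyl 2,4-dihydroxy-6-methyl-3-(trimethylsilyl)benzoate F7. Tf2O (one equivalent) and pyridine at low temperature should sulfonylate only the non-chelated, more acidic C4 phenol to give ring-B benzyl 2-hydroxy-6-methyl-4-(trifluoromethanesulfonyloxy)-3-(trimethylsilyl)benzoate F8. The chelated C2 phenol is then allylated without free phenoxide, by allyl bromide and Ag2O in CH2Cl2 in the dark, to give 19; carbonate bases are avoided here because a C2 phenoxide beside the silane and the triflate could release the aryne early.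

Step 3. The strong base may remove a proton from a silicon-bound methyl group, or ring metalation at the crowded position beside the methyl group may stay incomplete; either gives the wrong or no carboxylation. Fallback (sets out from 2, returns at 6): the carbanion is made by halogen–lithium exchange at a carbon fixed beforehand by electrophilic bromination. NBS in MeCN should brominate 2 beside the methyl group, para to one acetal and ortho to the other, to give 2-bromo-1,5-bis(methoxymethoxy)-3-methylbenzene F9. Lithium 2,2,6,6-tetramethylpiperidide with TMSCl present in the flask (THF, −78 °C) should silylate the position between the two acetals to give [3-bromo-2,6-bis(methoxymethoxy)-4-methylphenyl]trimethylsilane F10. t-BuLi (two equivalents, −78 °C) should then generate the aryllithium 5 by bromine–lithium exchange, and CO2 should give 6.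

Further compounds
F1 | step 12 | 2,6-bis(methoxymethoxy)-4-methylbenzaldehyde | COCOc1cc(C)cc(OCOC)c1C=O
F2 | step 12 | 2-(dimethoxymethyl)-1,3-bis(methoxymethoxy)-5-methylbenzene | COCOc1cc(C)cc(OCOC)c1C(OC)OC
F3 | step 12 | [3-(dimethoxymethyl)-2,4-bis(methoxymethoxy)-6-methylphenyl]lithium | COCOc1cc(C)c([Li])c(OCOC)c1C(OC)OC
F4 | step 12 | 3-formyl-2,4-bis(methoxymethoxy)-6-methylbenzoic acid | COCOc1cc(C)c(C(=O)O)c(OCOC)c1C=O
F5 | step 12 | [3,5-bis(allyloxy)-2-(allyloxycarbonyl)-4-methylphenyl]methyl 3-formyl-2,4-bis(methoxymethoxy)-6-methylbenzoate | COCOc1cc(C)c(C(=O)OCc2cc(OCC=C)c(C)c(OCC=C)c2C(=O)OCC=C)c(OCOC)c1C=O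
F6 | step 12 | [3,5-bis(allyloxy)-2-(allyloxycarbonyl)-4-methylphenyl]methyl 3-formyl-2,4-dihydroxy-6-methylbenzoate | Cc1cc(O)c(C=O)c(O)c1C(=O)OCc1cc(OCC=C)c(C)c(OCC=C)c1C(=O)OCC=C
F7 | step 8 | [3,5-bis(allyloxy)-2-(allyloxycarbonyl)-4-methylphenyl]methyl 2,4-dihydroxy-6-methyl-3-(trimethylsilyl)benzoate | Cc1cc(O)c([Si](C)(C)C)c(O)c1C(=O)OCc1cc(OCC=C)c(C)c(OCC=C)c1C(=O)OCC=C
F8 | step 8 | [3,5-bis(allyloxy)-2-(allyloxycarbonyl)-4-methylphenyl]methyl 2-hydroxy-6-methyl-4-(trifluoromethanesulfonyloxy)-3-(trimethylsilyl)benzoate | Cc1cc(OS(=O)(=O)C(F)(F)F)c([Si](C)(C)C)c(O)c1C(=O)OCc1cc(OCC=C)c(C)c(OCC=C)c1C(=O)OCC=C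
F9 | step 3 | 2-bromo-1,5-bis(methoxymethoxy)-3-methylbenzene | COCOc1cc(C)c(Br)c(OCOC)c1
F10 | step 3 | [3-bromo-2,6-bis(methoxymethoxy)-4-methylphenyl]trimethylsilane | COCOc1cc(C)c(Br)c(OCOC)c1[Si](C)(C)C
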